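The route rests on opening the pyranone ring of the 5,7-dihydroxyflavanone unit across O1–C2 and C4–C3 at the flavone oxidation level. C2 is an aryl ketone carbon and C3 its α-methylene, both already present in the C2–C3–C3''–C2'' chain of a symmetrical 1,4-diaryl-1,4-diketone. In one operation the enolate of a 3-phenacylflavone (the 7-methoxy unit, built likewise) is acylated at C3 by a salicylic acid acetonide, whose released phenol O1 then closes onto C2 with loss of water. The resulting flat, achiral 3,3''-biflavone is finally saturated by a double asymmetric syn-hydrogenation that sets all four stereocentres (2,3-cis in both rings).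

Key step: step 5

Remark: the target is (2R,3R,2''R,3''R), that is 2,3-cis in both flavanone rings; unprimed locants refer to the 5,7-dihydroxy unit (unit A), double-primed locants to the 5-hydroxy-7-methoxy unit (unit B).
Assumption: acetonide 1 and diketone 5 are taken as catalogue compounds (otherwise one step each, from 2,4,6-trihydroxybenzoic acid and from anisole with succinyl chloride).

Step 1
Reactants: 1 5,7-dihydroxy-2,2-dimethyl-4H-1,3-benzodioxin-4-one
Product: 2 5,7-bis(benzyloxy)-2,2-dimethyl-4H-1,3-benzodioxin-4-one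
Conditions: BnBr (2.4 equiv), K2CO3, DMF, 60 °C
Reagents that add atoms: benzyl bromide BrCc1ccccc1
Why: Williamson etherification of both phenols (the chelated 5-OH needs warming), the lactone-ketal being stable to aprotic carbonate; no stereocentre.

Step 2
Reactants: 1 5,7-dihydroxy-2,2-dimethyl-4H-1,3-benzodioxin-4-one
Product: 3 5-hydroxy-7-methoxy-2,2-dimethyl-4H-1,3-benzodioxin-4-one
Conditions: MeI (1.05 equiv), K2CO3 (1.1 equiv), acetone, 25 °C
Reagents that add atoms: iodomethane CI
Why: Williamson etherification that should stop at O7 because the 5-OH is hydrogen-bonded to the lactone carbonyl and much less nucleophilic; no stereocentre.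

Step 3
Reactants: 3 5-hydroxy-7-methoxy-2,2-dimethyl-4H-1,3-benzodioxin-4-one
Product: 4 5-(benzyloxy)-7-methoxy-2,2-dimethyl-4H-1,3-benzodioxin-4-one
Conditions: BnBr (1.5 equiv), K2CO3, DMF, 60 °C
Reagents that add atoms: benzyl bromide BrCc1ccccc1
Why: Williamson etherification of the remaining chelated phenol under forcing aprotic conditions; no stereocentre.

Step 4
Reactants: 4 5-(benzyloxy)-7-methoxy-2,2-dimethyl-4H-1,3-benzodioxin-4-one; 5 1,4-bis(4-methoxyphenyl)butane-1,4-dione
Product: 7 5-(benzyloxy)-7-methoxy-2-(4-methoxyphenyl)-3-[2-(4-methoxyphenyl)-2-oxoethyl]-4H-chromen-4-one, via aryl triketone 6 (not isolated)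
Conditions: 5 (2.2 equiv), LiN(SiMe3)2 (2.2 equiv), THF, −78 °C; 4 (1.0 equiv), −78 → 0 °C; then 2 M HCl, MeOH–THF, 50 °C (excess 5 recovered)
Reagents that add atoms: none
Why: Crossed Claisen acylation of the mono-enolate of 5 by the lactone carbonyl of 4 with loss of acetone (excess 5 suppresses double acylation), then Baker–Venkataraman-type cyclodehydration of the freed phenol onto the adjacent 4-methoxybenzoyl carbonyl (six-membered closure; the distal ketone would need a seven-membered ring); no stereocentre.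

Step 5
Reactants: 7 5-(benzyloxy)-7-methoxy-2-(4-methoxyphenyl)-3-[2-(4-methoxyphenyl)-2-oxoethyl]-4H-chromen-4-one; 2 5,7-bis(benzyloxy)-2,2-dimethyl-4H-1,3-benzodioxin-4-one
Product: 9 5,7-bis(benzyloxy)-3-[5-(benzyloxy)-7-methoxy-2-(4-methoxyphenyl)-4-oxo-4H-chromen-3-yl]-2-(4-methoxyphenyl)-4H-chromen-4-one, via flavonyl triketone 8 (not isolated)
Conditions: LiN(SiMe3)2 (2.2 equiv), THF, −78 °C; 2 (1.2 equiv), −78 → 25 °C; then 2 M HCl, MeOH–THF, 50 °C
Reagents that add atoms: none
Why: LiN(SiMe3)2 deprotonates the only enolisable position of 7, the CH2 between the 4-methoxybenzoyl group and C3'' of the flavone; this carbon (future C3) attacks the lactone carbonyl (future C4) of 2, and collapse of the tetrahedral intermediate expels acetone and frees the phenoxide (future O1) to give triketone 8 as its chelated enolate. On acidification the phenol adds to the 4-methoxybenzoyl carbonyl (future C2) to give a 2-hydroxyflavanone hemiketal that dehydrates to the chromone, so C4–C3 and O1–C2 are both made in one pot. The closest known reaction type is the crossed Claisen acylation of a ketone enolate by a salicylate followed by Baker–Venkataraman-type cyclodehydration of the 2-hydroxyaryl 1,3-diketone to a flavone. The pyranone ring closes by 6-exo-trig addition of O1 to the C2 carbonyl followed by elimination of water. No stereocentre is created: 8 is a configurationally labile 1,3-diketone and 9 is achiral apart from a possible C3–C3'' axis that step 6 removes. The step needs C- rather than O-acylation and closure onto C2 only; the lithium-chelated enolate and the rigid cyclic acyl donor favour C-acylation, and the 4-methoxybenzoyl carbonyl is the only carbonyl that can reach O1 through a six-membered ring.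

Step 6
Reactants: 9 5,7-bis(benzyloxy)-3-[5-(benzyloxy)-7-methoxy-2-(4-methoxyphenyl)-4-oxo-4H-chromen-3-yl]-2-(4-methoxyphenyl)-4H-chromen-4-one
Product: 11 (2R,3R)-5,7-bis(benzyloxy)-3-[(2R,3R)-5-(benzyloxy)-7-methoxy-2-(4-methoxyphenyl)-4-oxochroman-3-yl]-2-(4-methoxyphenyl)chroman-4-one, via biflavan-4,4''-diol 10 (not isolated)
Conditions: H2 (100 bar), [Ru(cod)(2-methylallyl)2] (10 mol%), SINpEt·HBF4 (20 mol%, the antipode that leads to the 2R series), KOtBu (20 mol%), toluene, 40 °C; then Dess–Martin periodinane, CH2Cl2, 0 → 25 °C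
Reagents that add atoms: none
Why: Proposed new method: the chiral Ru–NHC hydride (NHC from SINpEt·HBF4, 1,3-bis[1-(naphthalen-1-yl)ethyl]-4,5-dihydroimidazolium tetrafluoroborate) is expected to add H2 syn across each tetrasubstituted C2=C3 enol-ether bond (hydride to C2, protonolysis of the Ru–C3 bond on the same face), so each ring should emerge 2,3-cis; the catalyst, addressing two near-identical flavone halves (both rotamers about C3–C3'' converge), should select the same enantioface twice to give 2R,3R,2''R,3''R, a face error being diverted mainly into the separable unlike diastereomer; rapid over-reduction of C4=O removes the acidic C3–H from the reach of the base, and the periodinane then returns both ketones under non-epimerising conditions; the closest known reaction type is the Ru–NHC-catalysed asymmetric hydrogenation of simple flavones and chromones to flavanols with re-oxidation to flavanones, not yet shown on 3-substituted flavones.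

Step 7
Reactants: 11 (2R,3R)-5,7-bis(benzyloxy)-3-[(2R,3R)-5-(benzyloxy)-7-methoxy-2-(4-methoxyphenyl)-4-oxochroman-3-yl]-2-(4-methoxyphenyl)chroman-4-one
Product: 12 (2R,3R)-5,7-dihydroxy-3-[(2R,3R)-5-hydroxy-7-methoxy-2-(4-methoxyphenyl)-4-oxochroman-3-yl]-2-(4-methoxyphenyl)chroman-4-one
Conditions: H2 (1 atm), Pd/C (10%), EtOAc–MeOH, 25 °C
Reagents that add atoms: none
Why: Heterogeneous hydrogenolysis of the three benzyl ethers under neutral conditions, chosen so that neither C3/C3'' (enolisation) nor C2/C2'' (retro-oxa-Michael ring opening) can epimerise; no new stereocentre.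

Compound list
1 | 5,7-dihydroxy-2,2-dimethyl-4H-1,3-benzodioxin-4-one | CC1(C)OC(=O)c2c(O)cc(O)cc2O1 | starting material
2 | 5,7-bis(benzyloxy)-2,2-dimethyl-4H-1,3-benzodioxin-4-one | CC1(C)OC(=O)c2c(OCc3ccccc3)cc(OCc3ccccc3)cc2O1 | intermediate
3 | 5-hydroxy-7-methoxy-2,2-dimethyl-4H-1,3-benzodioxin-4-one | CC1(C)OC(=O)c2c(O)cc(OC)cc2O1 | intermediate
4 | 5-(benzyloxy)-7-methoxy-2,2-dimethyl-4H-1,3-benzodioxin-4-one | CC1(C)OC(=O)c2c(OCc3ccccc3)cc(OC)cc2O1 | intermediate
5 | 1,4-bis(4-methoxyphenyl)butane-1,4-dione | COc1ccc(cc1)C(=O)CCC(=O)c1ccc(OC)cc1 | starting material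
6 | 2-[2-(benzyloxy)-6-hydroxy-4-methoxybenzoyl]-1,4-bis(4-methoxyphenyl)butane-1,4-dione (labile CH, drawn without configuration) | COc1ccc(cc1)C(=O)CC(C(=O)c1ccc(OC)cc1)C(=O)c1c(O)cc(OC)cc1OCc1ccccc1 | intermediate (not isolated)
7 | 5-(benzyloxy)-7-methoxy-2-(4-methoxyphenyl)-3-[2-(4-methoxyphenyl)-2-oxoethyl]-4H-chromen-4-one | COc1ccc(cc1)C(=O)CC1=C(c2ccc(OC)cc2)Oc2cc(OC)cc(OCc3ccccc3)c2C1=O | intermediate
8 | 1-[2,4-bis(benzyloxy)-6-hydroxyphenyl]-2-[5-(benzyloxy)-7-methoxy-2-(4-methoxyphenyl)-4-oxo-4H-chromen-3-yl]-3-(4-methoxyphenyl)propane-1,3-dione (labile CH, drawn without configuration) | COc1ccc(cc1)C(=O)C(C(=O)c1c(O)cc(OCc2ccccc2)cc1OCc1ccccc1)C1=C(c2ccc(OC)cc2)Oc2cc(OC)cc(OCc3ccccc3)c2C1=O | intermediate (not isolated)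
9 | 5,7-bis(benzyloxy)-3-[5-(benzyloxy)-7-methoxy-2-(4-methoxyphenyl)-4-oxo-4H-chromen-3-yl]-2-(4-methoxyphenyl)-4H-chromen-4-one (unsymmetrical 3,3''-biflavone) | COc1ccc(cc1)C1=C(C2=C(c3ccc(OC)cc3)Oc3cc(OC)cc(OCc4ccccc4)c3C2=O)C(=O)c2c(OCc3ccccc3)cc(OCc3ccccc3)cc2O1 | intermediate
10 | 4,4''-diol of 11: 2,3-cis in both rings with the C2, C3, C2'', C3'' configuration of 11; C4 and C4'' epimers, drawn without configuration there | COc1ccc([C@@H]2Oc3cc(OCc4ccccc4)cc(OCc4ccccc4)c3C(O)[C@@H]2[C@H]2C(O)c3c(OCc4ccccc4)cc(OC)cc3O[C@H]2c2ccc(OC)cc2)cc1 | intermediate (not isolated)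
11 | (2R,3R)-5,7-bis(benzyloxy)-3-[(2R,3R)-5-(benzyloxy)-7-methoxy-2-(4-methoxyphenyl)-4-oxochroman-3-yl]-2-(4-methoxyphenyl)chroman-4-one | COc1ccc([C@@H]2Oc3cc(OCc4ccccc4)cc(OCc4ccccc4)c3C(=O)[C@@H]2[C@H]2C(=O)c3c(OCc4ccccc4)cc(OC)cc3O[C@H]2c2ccc(OC)cc2)cc1 | intermediate
12 | (2R,3R)-5,7-dihydroxy-3-[(2R,3R)-5-hydroxy-7-methoxy-2-(4-methoxyphenyl)-4-oxochroman-3-yl]-2-(4-methoxyphenyl)chroman-4-one | COc1ccc([C@@H]2Oc3cc(O)cc(O)c3C(=O)[C@@H]2[C@H]2C(=O)c3c(O)cc(OC)cc3O[C@H]2c2ccc(OC)cc2)cc1 | target

Total step count: 7. Longest linear sequence: 6 steps (1 → 3 → 4 → 7 → 9 → 11 → 12; steps 2 to 7).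

Steps most likely to fail

Step 6. The catalyst may fail to turn over at two tetrasubstituted, mutually shielding C2=C3 bonds. Facial selectivity may erode in the second reduction, or C3 may epimerise under the residual base before the carbonyls are reduced. The fallback uses known chemistry and sets out from 9. Heterogeneous hydrogenation (H2, 50 bar, Pd/C, EtOAc–AcOH, 40 °C) adds hydrogen syn at the metal surface, the established way from flavones to 2,3-cis flavanones, and removes the benzyl ethers in the same operation. The crude is then racemic cis,cis material: 12 together with its enantiomer, the (2S,3S,2''S,3''S) isomer F1, and the unlike cis,cis isomers, the (2R,3R,2''S,3''S) isomer F2 and the (2S,3S,2''R,3''R) isomer F3. Silica gel chromatography removes F2 and F3, and preparative chromatography on a chiral stationary phase separates 12 from F1. The fallback comes back to the route at 12, so step 7 is not needed.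

Step 5. The hindered enolate of 7 may be O-acylated or not acylated at all, and triketone 8 may suffer retro-Claisen cleavage in the acid stage. The fallback sets out from 7 and replaces the ionic acylation by a pericyclic one. Compound 7 is converted (Me3SiOTf, Et3N, CH2Cl2, 0 °C) into its (Z)-trimethylsilyl enol ether F4. Irradiation (300 nm, CH2Cl2, 25 °C) of acetonide 2 in its presence expels acetone to give the ortho-quinoid ketene, whose sp-hybridised acyl carbon is unhindered. Inverse-electron-demand [4+2] cycloaddition across the enol ether (ketene carbon to C3, ring oxygen to C2) gives the 2-(trimethylsilyloxy)flavanone cycloadduct F5 (racemic, not isolated). This loses trimethylsilanol on mild acidic work-up and comes back to the route at 9, with both bonds of the pyranone ring again made in one operation.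

Step 4. Diketone 5 may be acylated twice, and in the acid stage the 1,4-dicarbonyl array of 6 may close to a furan (Paal–Knorr) instead of cyclodehydrating to the chromone. The fallback sets out from 4 and installs the 1,4-dicarbonyl unit only after the pyranone ring exists. Claisen acylation of the lithium enolate of 1-(4-methoxyphenyl)ethanone with 4 (LiN(SiMe3)2, THF, −78 → 0 °C) gives the β-diketone 1-[2-(benzyloxy)-6-hydroxy-4-methoxyphenyl]-3-(4-methoxyphenyl)propane-1,3-dione F6. This is cyclodehydrated in the same pot (HCl, MeOH, 50 °C) to 5-(benzyloxy)-7-methoxy-2-(4-methoxyphenyl)-4H-chromen-4-one F7. Lithiation at C3 and iodination (LiN(iPr)2, I2, THF, −78 °C) gives the 3-iodoflavone F8. Palladium-catalysed α-arylation-type coupling of the enolate of 1-(4-methoxyphenyl)ethanone with F8 (Pd2(dba)3, Xantphos, K3PO4, toluene, 80 °C) then comes back to the route at 7.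

Further compounds
F1 | step 6 | (2S,3S)-5,7-dihydroxy-3-[(2S,3S)-5-hydroxy-7-methoxy-2-(4-methoxyphenyl)-4-oxochroman-3-yl]-2-(4-methoxyphenyl)chroman-4-one | COc1ccc([C@H]2Oc3cc(O)cc(O)c3C(=O)[C@H]2[C@@H]2C(=O)c3c(O)cc(OC)cc3O[C@@H]2c2ccc(OC)cc2)cc1
F2 | step 6 | (2R,3R)-5,7-dihydroxy-3-[(2S,3S)-5-hydroxy-7-methoxy-2-(4-methoxyphenyl)-4-oxochroman-3-yl]-2-(4-methoxyphenyl)chroman-4-one | COc1ccc([C@@H]2Oc3cc(O)cc(O)c3C(=O)[C@@H]2[C@@H]2C(=O)c3c(O)cc(OC)cc3O[C@@H]2c2ccc(OC)cc2)cc1
F3 | step 6 | (2S,3S)-5,7-dihydroxy-3-[(2R,3R)-5-hydroxy-7-methoxy-2-(4-methoxyphenyl)-4-oxochroman-3-yl]-2-(4-methoxyphenyl)chroman-4-one | COc1ccc([C@H]2Oc3cc(O)cc(O)c3C(=O)[C@H]2[C@H]2C(=O)c3c(O)cc(OC)cc3O[C@H]2c2ccc(OC)cc2)cc1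
F4 | step 5 | 5-(benzyloxy)-7-methoxy-2-(4-methoxyphenyl)-3-[(Z)-2-(4-methoxyphenyl)-2-(trimethylsilyloxy)ethenyl]-4H-chromen-4-one | COc1ccc(cc1)/C(O[Si](C)(C)C)=C/C1=C(c2ccc(OC)cc2)Oc2cc(OC)cc(OCc3ccccc3)c2C1=O
F5 | step 5 | 5,7-bis(benzyloxy)-3-[5-(benzyloxy)-7-methoxy-2-(4-methoxyphenyl)-4-oxo-4H-chromen-3-yl]-2-(4-methoxyphenyl)-2-(trimethylsilyloxy)chroman-4-one (racemic; silyloxy group and flavonyl group cis, one enantiomer drawn) | COc1ccc(cc1)[C@@]2(O[Si](C)(C)C)Oc3cc(OCc4ccccc4)cc(OCc4ccccc4)c3C(=O)[C@@H]2C2=C(c3ccc(OC)cc3)Oc3cc(OC)cc(OCc4ccccc4)c3C2=O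
F6 | step 4 | 1-[2-(benzyloxy)-6-hydroxy-4-methoxyphenyl]-3-(4-methoxyphenyl)propane-1,3-dione | COc1ccc(cc1)C(=O)CC(=O)c1c(O)cc(OC)cc1OCc1ccccc1
F7 | step 4 | 5-(benzyloxy)-7-methoxy-2-(4-methoxyphenyl)-4H-chromen-4-one | COc1ccc(cc1)C1=CC(=O)c2c(OCc3ccccc3)cc(OC)cc2O1
F8 | step 4 | 5-(benzyloxy)-3-iodo-7-methoxy-2-(4-methoxyphenyl)-4H-chromen-4-one | COc1ccc(cc1)C1=C(I)C(=O)c2c(OCc3ccccc3)cc(OC)cc2O1
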